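## Retrosynthetic overview

1. The only ring of the target is the 36-membered lactone (C1–C35 plus the ring oxygen; C1 = lactone carbonyl, C35 = carbinol carbon on the ring oxygen, C36–C40 = side chain). It is closed last, at the C16–C17 bond, followed only by saturation of a C15≡C16 alkyne and global deprotection.
2. Enabling feature: C17 is a secondary carbinol, and its neighbour C16 belongs to the C14–C16 trimethylene link of the C13/C17 1,5-diol. C15–C16 can therefore be carried as an alkyne whose terminus C16 (alkynyl iodide → alkynylchromium) attacks a C17 aldehyde; the two sp carbons fit without strain in the 36-membered ring, and a chiral ligand on chromium sets C17.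
3. The seco compound comes from fragment W (C4–C16) and fragment E (C1–C3 + C17–C40) by B-alkyl Suzuki coupling at C3–C4. The partner is a (Z)-β-iodoenoate ester already placed on O–C35, so the ester bond is made early on a small fragment and the Z geometry comes from the vinyl iodide.
4. Fragment E: C17–C28 methyl ketone + C29–C40 aldehyde by 1,5-anti boron aldol (C28–C29), then anti reduction (C27) and oxidative p-methoxybenzylidene acetal formation. Fragment W: chiral-pool syn-diol acetonide (C5–C10), Wittig extension, catalytic asymmetric propargylation (C13).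
5. Ring order: the temporary acetonide (C7/C9) and p-methoxybenzylidene acetal (C25/C27) are formed first, the macrocycle is closed at C16–C17, and both temporary rings are removed in the last step.

Key step: step 35

## Remarks

- Numbering: intermediates are described with the target locants C1–C40 defined above; the SMILES carry the stereochemistry.
- Assumption: for the catalyst-controlled steps 5 and 35 the ligand antipode is the one that a model aliphatic aldehyde shows to give the drawn carbinol. For step 35 the ligand L is N-[2-(4-isopropyl-4,5-dihydro-1,3-oxazol-2-yl)-6-methylphenyl]methanesulfonamide, CC(C)C1COC(=N1)c1cccc(C)c1NS(C)(=O)=O.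
- Abbreviations: TBS = tert-butyldimethylsilyl, PMB = 4-methoxybenzyl, Ipc = isopinocampheyl, 9-BBN = 9-borabicyclo[3.3.1]nonane, DMP = Dess–Martin periodinane.

## Route

### Fragment W (C4–C16)

Step 1
Reactants: 1 tert-butyl 2-[(4R,6S)-6-(hydroxymethyl)-2,2-dimethyl-1,3-dioxan-4-yl]acetate
Product: 2 tert-butyl 2-[(4R,6S)-6-formyl-2,2-dimethyl-1,3-dioxan-4-yl]acetate
Conditions: DMP, CH2Cl2, 0 °C → rt
Reagents that add atoms: none
Why: Dess–Martin oxidation should give the α-alkoxy aldehyde (C10) under non-basic conditions without epimerising C9.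

Step 2
Reactants: 2; 3 [3-(benzyloxy)propyl]triphenylphosphonium bromide
Product: 4 tert-butyl 2-[(4R,6S)-6-[(Z)-4-(benzyloxy)but-1-en-1-yl]-2,2-dimethyl-1,3-dioxan-4-yl]acetate
Conditions: 3, NaHMDS, THF, 0 °C; then 2, −78 °C → rt
Reagents that add atoms: none
Why: Wittig olefination with the non-stabilised ylide adds C11–C13; the alkene geometry is irrelevant because it is hydrogenated next.

Step 3
Reactants: 4
Product: 5 tert-butyl 2-[(4R,6R)-6-(4-hydroxybutyl)-2,2-dimethyl-1,3-dioxan-4-yl]acetate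
Conditions: H2 (1 atm), palladium on carbon (Pd/C), EtOAc/EtOH, rt
Reagents that add atoms: none
Why: Heterogeneous hydrogenation should saturate C10=C11 and hydrogenolyse the benzyl ether in one operation, leaving acetonide and tert-butyl ester intact.

Step 4
Reactants: 5
Product: 6 tert-butyl 2-[(4R,6R)-2,2-dimethyl-6-(4-oxobutyl)-1,3-dioxan-4-yl]acetate
Conditions: DMP, CH2Cl2, 0 °C → rt
Reagents that add atoms: none
Why: Dess–Martin oxidation of the primary alcohol should give the C13 aldehyde.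

Step 5
Reactants: 6; 7 trimethyl[3-(4,4,5,5-tetramethyl-1,3,2-dioxaborolan-2-yl)prop-1-yn-1-yl]silane
Product: 8 tert-butyl 2-[(4R,6R)-6-[(4R)-4-hydroxy-7-(trimethylsilyl)hept-6-yn-1-yl]-2,2-dimethyl-1,3-dioxan-4-yl]acetate
Conditions: Cu(O2CiPr)2 (5 mol%), LiOtBu (8 mol%), MeO-BIBOP (one antipode, 6 mol%), THF, −30 °C
Reagents that add atoms: none
Why: Copper-catalysed asymmetric propargylation (B-to-Cu exchange to an allenylcopper, SE2' addition to the aldehyde) should give the silyl-capped homopropargylic alcohol, C13 being set by the chiral bisphosphine because the existing stereocentres are remote.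

Step 6
Reactants: 8
Product: 9 tert-butyl 2-[(4R,6R)-6-[(4R)-4-[(tert-butyldimethylsilyl)oxy]-7-(trimethylsilyl)hept-6-yn-1-yl]-2,2-dimethyl-1,3-dioxan-4-yl]acetate
Conditions: TBSCl, imidazole, DMF, rt
Reagents that add atoms: tert-butyldimethylsilyl chloride, CC(C)(C)[Si](C)(C)Cl
Why: Standard silylation protects the C13 hydroxyl.

Step 7
Reactants: 9
Product: 10 2-[(4R,6R)-6-[(4R)-4-[(tert-butyldimethylsilyl)oxy]-7-(trimethylsilyl)hept-6-yn-1-yl]-2,2-dimethyl-1,3-dioxan-4-yl]acetaldehyde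
Conditions: iBu2AlH (1.1 equiv), CH2Cl2, −78 °C; Rochelle salt work-up
Reagents that add atoms: none
Why: Partial reduction of the tert-butyl ester with iBu2AlH at −78 °C should stop at the aldehyde (C5) through the stable tetrahedral aluminate.

Step 8
Reactants: 10; 11 methyltriphenylphosphonium bromide
Product: 12 (4S,6R)-4-allyl-6-[(4R)-4-[(tert-butyldimethylsilyl)oxy]-7-(trimethylsilyl)hept-6-yn-1-yl]-2,2-dimethyl-1,3-dioxane (fragment W)
Conditions: 11, NaHMDS, THF, 0 °C; then 10, −78 → 0 °C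
Reagents that add atoms: none
Why: Wittig methylenation with a salt-free ylide at low temperature should install C4 as the terminal alkene without β-elimination of the acetonide oxygen.

### Iodo acid (C1–C3)

Step 9
Reactants: 13 but-2-ynoic acid
Product: 14 (Z)-3-iodobut-2-enoic acid
Conditions: NaI, AcOH, 110 °C
Reagents that add atoms: sodium iodide, [Na+].[I-]
Why: Anti hydroiodination of the ynoic acid places iodine cis to the carboxyl group and so fixes the future C2=C3 geometry.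

### Ketone C17–C28

Step 10
Reactants: 15 rac-2-(but-3-en-1-yl)oxirane
Product: 16 (S)-2-(but-3-en-1-yl)oxirane
Conditions: (S,S)-(salen)Co(OAc) [salen = N,N'-bis(3,5-di-tert-butylsalicylidene)cyclohexane-1,2-diamine] (0.5 mol%), H2O (0.55 equiv), 0 °C → rt; distillation
Reagents that add atoms: none
Why: Jacobsen hydrolytic kinetic resolution should hydrolyse the (R)-epoxide selectively and leave the (S)-epoxide, which carries the C21 stereocentre.

Step 11
Reactants: 16; 17 (3-bromopropoxy)(tert-butyl)dimethylsilane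
Product: 18 (R)-9-[(tert-butyldimethylsilyl)oxy]non-1-en-5-ol
Conditions: 17, Mg, THF; then CuI (10 mol%), 16, −30 → 0 °C
Reagents that add atoms: none
Why: Copper-catalysed Grignard opening at the terminal epoxide carbon (C20) adds C17–C19 and leaves the C21 stereocentre untouched.

Step 12
Reactants: 18
Product: 19 (R)-5,9-bis[(tert-butyldimethylsilyl)oxy]non-1-ene
Conditions: TBSCl, imidazole, DMF, rt
Reagents that add atoms: tert-butyldimethylsilyl chloride, CC(C)(C)[Si](C)(C)Cl
Why: Standard silylation protects the C21 hydroxyl.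

Step 13
Reactants: 19
Product: 21 (S)-5,9-bis[(tert-butyldimethylsilyl)oxy]nonan-1-ol, via alkylborane 20 (not isolated)
Conditions: 9-BBN, THF, 0 °C → rt; then NaOH (aq.), H2O2, 0 °C
Reagents that add atoms: hydrogen peroxide, OO
Why: Anti-Markovnikov hydroboration–oxidation of the terminal alkene should give the C25 primary alcohol.

Step 14
Reactants: 21
Product: 22 (R)-5,9-bis[(tert-butyldimethylsilyl)oxy]nonanal
Conditions: DMP, CH2Cl2, 0 °C → rt
Reagents that add atoms: none
Why: Dess–Martin oxidation should give the C25 aldehyde.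

Step 15
Reactants: 22; 23 allylmagnesium bromide
Product: 24 (4S,8R)-8,12-bis[(tert-butyldimethylsilyl)oxy]dodec-1-en-4-ol
Conditions: (+)-Ipc2BOMe [from (−)-α-pinene], 23, Et2O, 0 °C → rt; then 22, −78 °C; NaOH, H2O2
Reagents that add atoms: none
Why: Brown allylboration through a closed chair transition state should set C25 under reagent control, the pinene antipode being chosen by the known facial preference of Ipc2B(allyl) toward unbranched aliphatic aldehydes.

Step 16
Reactants: 24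
Product: 25 (4S,8R)-8,12-bis[(tert-butyldimethylsilyl)oxy]-4-[(4-methoxybenzyl)oxy]dodec-1-ene
Conditions: NaH, PMBCl, Bu4NI (cat.), DMF, 0 °C → rt
Reagents that add atoms: 4-methoxybenzyl chloride, COc1ccc(CCl)cc1
Why: Williamson etherification installs the PMB ether needed for 1,5-anti induction in the aldol and later as the acetal precursor.

Step 17
Reactants: 25
Product: 26 (4S,8R)-8,12-bis[(tert-butyldimethylsilyl)oxy]-4-[(4-methoxybenzyl)oxy]dodecan-2-one (C17–C28 ketone)
Conditions: PdCl2 (10 mol%), CuCl, O2 (1 atm), DMF/H2O (7:1), rt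
Reagents that add atoms: water, O
Why: Wacker–Tsuji oxidation of the terminal alkene should give the β-alkoxy methyl ketone (C27 carbonyl, C28 methyl).

### Aldehyde C29–C40 carrying C1–C3

Step 18
Reactants: 27 methyl 5,5-dimethoxypentanoate
Product: 28 5,5-dimethoxypentanal
Conditions: iBu2AlH (1.05 equiv), CH2Cl2, −78 °C
Reagents that add atoms: none
Why: Partial reduction of the methyl ester at −78 °C should give the C33 aldehyde with C29 masked as its dimethyl acetal.

Step 19
Reactants: 28; 23 allylmagnesium bromide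
Product: 29 (R)-8,8-dimethoxyoct-1-en-4-ol
Conditions: (−)-Ipc2BOMe [from (+)-α-pinene], 23, Et2O, 0 °C → rt; then 28, −78 °C; NaOH, H2O2
Reagents that add atoms: none
Why: Brown allylboration with the antipodal reagent should set C33 under reagent control.

Step 20
Reactants: 29
Product: 30 (R)-tert-butyl[(8,8-dimethoxyoct-1-en-4-yl)oxy]dimethylsilane
Conditions: TBSCl, imidazole, DMF, rt
Reagents that add atoms: tert-butyldimethylsilyl chloride, CC(C)(C)[Si](C)(C)Cl
Why: Silylation protects C33–OH before C35–OH exists, which differentiates the two oxygens of the later syn-1,3-diol.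

Step 21
Reactants: 30
Product: 32 (R)-3-[(tert-butyldimethylsilyl)oxy]-7,7-dimethoxyheptanal, via ozonide 31 (not isolated)
Conditions: O3, CH2Cl2, −78 °C; then PPh3, −78 °C → rt
Reagents that add atoms: ozone, [O-][O+]=O
Why: Ozonolysis with reductive work-up should cleave the terminal alkene to the C35 aldehyde much faster than ozone attacks the acetal.

Step 22
Reactants: 32; 33 (E)-but-2-ene
Product: 34 (3S,4R,6R)-6-[(tert-butyldimethylsilyl)oxy]-10,10-dimethoxy-3-methyldec-1-en-4-ol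
Conditions: 33, KOtBu, nBuLi, THF, −78 → −45 °C; (−)-Ipc2BOMe [from (+)-α-pinene], −78 °C; BF3·OEt2; then 32, −78 °C; NaOH, H2O2
Reagents that add atoms: none
Why: Brown (E)-crotylboration should set C35 and C36 together, the anti relation coming from the E-crotyl geometry in the chair transition state and the absolute sense from the Ipc groups (reagent control over the β-silyloxy bias).

Step 23
Reactants: 34; 35 (Z)-hex-3-ene
Product: 36 (5S,6R,8R)-8-[(tert-butyldimethylsilyl)oxy]-12,12-dimethoxy-5-methyldodec-3-en-6-ol (E/Z mixture)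
Conditions: 35 (10 equiv), second-generation Grubbs catalyst RuCl2(H2IMes)(PCy3)(=CHPh) (5 mol%), CH2Cl2, 40 °C
Reagents that add atoms: none
Why: Cross-metathesis of the terminal vinyl group with excess symmetrical alkene should add C39–C40.

Step 24
Reactants: 36
Product: 37 (5R,7R,8S)-5-[(tert-butyldimethylsilyl)oxy]-1,1-dimethoxy-8-methyldodecan-7-ol
Conditions: H2 (1 atm), PtO2, EtOAc, rt
Reagents that add atoms: none
Why: Hydrogenation over platinum should saturate C37=C38 with little double-bond migration, so the allylic C36 centre is kept.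

Step 25
Reactants: 37; 14 (Z)-3-iodobut-2-enoic acid
Product: 38 (5R,7R,8S)-5-[(tert-butyldimethylsilyl)oxy]-1,1-dimethoxy-8-methyldodecan-7-yl (Z)-3-iodobut-2-enoate
Conditions: 14, DCC, DMAP (cat.), CH2Cl2, 0 °C → rt
Reagents that add atoms: none
Why: Steglich esterification of the only free hydroxyl (C35) forms the future lactone C–O bond on a small fragment.

Step 26
Reactants: 38
Product: 39 (5R,7R,8S)-5-[(tert-butyldimethylsilyl)oxy]-8-methyl-1-oxododecan-7-yl (Z)-3-iodobut-2-enoate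
Conditions: PPTS (cat.), acetone/H2O (10:1), 45 °C
Reagents that add atoms: water, O
Why: Mild acid hydrolysis of the dimethyl acetal should release the C29 aldehyde while the secondary TBS ether and the ester survive.

### Fragment E

Step 27
Reactants: 26; 39
Product: 41 aldol adduct with C29 carbinol and C27 ketone, via enol borinate 40 (not isolated)
Conditions: (c-Hex)2BCl, Et3N, Et2O, 0 °C (enolisation of 26); then 39, −78 → −20 °C; pH 7 buffer, MeOH, H2O2, 0 °C
Reagents that add atoms: none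
Why: Paterson-type boron aldol of the β-PMB-oxy methyl ketone should form C28–C29 with 1,5-anti induction from C25, which sets C29.

Step 28
Reactants: 41
Product: 42 C27,C29-anti diol
Conditions: Me4NBH(OAc)3, MeCN/AcOH (1:1), −30 °C
Reagents that add atoms: none
Why: Evans–Saksena reduction delivers hydride intramolecularly from the C29 alkoxyborohydride and should set C27 anti to C29 (and so syn to C25).

Step 29
Reactants: 42
Product: 43 C25/C27 p-methoxybenzylidene acetal with free C29 hydroxyl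
Conditions: DDQ, 4 Å molecular sieves, CH2Cl2, 0 °C
Reagents that add atoms: none
Why: Anhydrous DDQ oxidation of the PMB ether (Oikawa–Yonemitsu) gives an oxocarbenium ion that the 1,3-syn C27 hydroxyl traps as the all-equatorial six-membered acetal, which protects C25 and C27 and leaves C29–OH free.

Step 30
Reactants: 43
Product: 44 fragment E: C1–C3 iodoenoate on O–C35, TBS ethers at C17, C21, C29 and C33, C25/C27 acetal
Conditions: TBSOTf, 2,6-lutidine, CH2Cl2, −78 °C
Reagents that add atoms: tert-butyldimethylsilyl trifluoromethanesulfonate, CC(C)(C)[Si](C)(C)OS(=O)(=O)C(F)(F)F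
Why: Silylation of the remaining C29 hydroxyl leaves every protecting group of the fragment acid-labile.

### Union and endgame

Step 31
Reactants: 12; 44
Product: 46 seco ester with C16 trimethylsilyl alkyne and C17 silyl ether, via alkylborane 45 (not isolated)
Conditions: 12, 9-BBN, THF, rt; then 44, Pd(dppf)Cl2 (10 mol%), AsPh3, Cs2CO3, DMF/THF/H2O, rt
Reagents that add atoms: none
Why: B-alkyl Suzuki–Miyaura coupling (9-BBN adds to the terminal alkene much faster than to the hindered silylalkyne) should form C3–C4 with retention of the Z geometry of the vinyl iodide.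

Step 32
Reactants: 46
Product: 47 seco C16 iodoalkyne
Conditions: N-iodosuccinimide, AgNO3 (10 mol%), acetone, rt, dark
Reagents that add atoms: N-iodosuccinimide, O=C1CCC(=O)N1I
Why: Silver-catalysed iododesilylation should convert the trimethylsilyl alkyne directly into the 1-iodoalkyne under neutral conditions.

Step 33
Reactants: 47
Product: 48 seco C17 primary alcohol
Conditions: HF·pyridine, pyridine, THF, 0 °C
Reagents that add atoms: none
Why: Buffered HF·pyridine should cleave the unhindered primary TBS ether much faster than the four secondary TBS ethers and leave both acetals.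

Step 34
Reactants: 48
Product: 49 seco C17 aldehyde with C16 iodoalkyne
Conditions: DMP, CH2Cl2, 0 °C → rt
Reagents that add atoms: none
Why: Dess–Martin oxidation should give the aldehyde without touching the iodoalkyne, the enoate or the acetals.

Step 35
Reactants: 49
Product: 51 36-membered propargylic alcohol (C15≡C16 and new C17 carbinol), via alkynylchromium species 50 (not isolated)
Conditions: CrCl2 (8 equiv), ligand L (8.8 equiv), Et3N (8.8 equiv), THF/MeCN, rt; 49 added by syringe pump over 12 h (final 1 mM); aqueous sodium serinate work-up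
Reagents that add atoms: none
Why: Proposed new method: divalent chromium reduces the C16 alkynyl iodide by two one-electron transfers to a trivalent alkynylchromium bearing the deprotonated oxazoline–sulfonamide ligand (50), which adds to the chromium-bound C17 aldehyde to give the chromium alkoxide of 51; the closest known reaction types are the Nozaki–Hiyama–Kishi macrocyclisation of iodoalkene aldehydes and the ligand-controlled intermolecular chromium-mediated alkynylation of aldehydes with 1-iodoalkynes, which have not been combined in one ring closure. The 36-membered ring (C1–C35 plus the ester oxygen) closes in a 36-exo-trig mode, and the linear C14–C15≡C16–C17 unit is accommodated without strain in a ring of this size. The new stereocentre C17 is set by the chiral ligand on chromium (reagent control), because the nearest stereocentres C13 and C21 are four bonds away and give no useful bias. The step needs intramolecular over intermolecular addition, secured by slow addition into excess chromium reagent at 1 mM, and aldehyde over ester selectivity, which is inherent to organochromium reagents; the Z-enoate, silyl ethers and both acetals are inert to CrCl2.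

Step 36
Reactants: 51
Product: 52 protected saturated 36-membered lactone
Conditions: H2 (1 atm), RhCl(PPh3)3 (20 mol%), benzene/EtOH (1:1), rt
Reagents that add atoms: none
Why: Homogeneous hydrogenation with RhCl(PPh3)3 should reduce the disubstituted alkyne through the cis-alkene to C15–C16 methylene groups while the trisubstituted conjugated C2=C3 enoate reacts far more slowly.

Step 37
Reactants: 52
Product: 53 target macrolide
Conditions: 48% aq. HF, MeCN/CH2Cl2, 0 °C → rt
Reagents that add atoms: none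
Why: Aqueous HF should cleave the four TBS ethers and hydrolyse the acetonide and the p-methoxybenzylidene acetal in one operation, the acidic medium disfavouring acyl migration from O–C35 to O–C33.

## Compound list

1 | tert-butyl 2-[(4R,6S)-6-(hydroxymethyl)-2,2-dimethyl-1,3-dioxan-4-yl]acetate | OC[C@@H]1C[C@H](CC(=O)OC(C)(C)C)OC(C)(C)O1 | starting material
2 | tert-butyl 2-[(4R,6S)-6-formyl-2,2-dimethyl-1,3-dioxan-4-yl]acetate | O=C[C@@H]1C[C@H](CC(=O)OC(C)(C)C)OC(C)(C)O1 | intermediate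
3 | [3-(benzyloxy)propyl]triphenylphosphonium bromide | [Br-].c1ccccc1COCCC[P+](c1ccccc1)(c1ccccc1)c1ccccc1 | starting material
4 | tert-butyl 2-[(4R,6S)-6-[(Z)-4-(benzyloxy)but-1-en-1-yl]-2,2-dimethyl-1,3-dioxan-4-yl]acetate | c1ccccc1COCC/C=C\[C@@H]1C[C@H](CC(=O)OC(C)(C)C)OC(C)(C)O1 | intermediate
5 | tert-butyl 2-[(4R,6R)-6-(4-hydroxybutyl)-2,2-dimethyl-1,3-dioxan-4-yl]acetate | OCCCC[C@@H]1C[C@H](CC(=O)OC(C)(C)C)OC(C)(C)O1 | intermediate
6 | tert-butyl 2-[(4R,6R)-2,2-dimethyl-6-(4-oxobutyl)-1,3-dioxan-4-yl]acetate | O=CCCC[C@@H]1C[C@H](CC(=O)OC(C)(C)C)OC(C)(C)O1 | intermediate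
7 | trimethyl[3-(4,4,5,5-tetramethyl-1,3,2-dioxaborolan-2-yl)prop-1-yn-1-yl]silane | C[Si](C)(C)C#CCB1OC(C)(C)C(C)(C)O1 | starting material
8 | tert-butyl 2-[(4R,6R)-6-[(4R)-4-hydroxy-7-(trimethylsilyl)hept-6-yn-1-yl]-2,2-dimethyl-1,3-dioxan-4-yl]acetate | C[Si](C)(C)C#CC[C@H](O)CCC[C@@H]1C[C@H](CC(=O)OC(C)(C)C)OC(C)(C)O1 | intermediate
9 | tert-butyl 2-[(4R,6R)-6-[(4R)-4-[(tert-butyldimethylsilyl)oxy]-7-(trimethylsilyl)hept-6-yn-1-yl]-2,2-dimethyl-1,3-dioxan-4-yl]acetate | C[Si](C)(C)C#CC[C@H](O[Si](C)(C)C(C)(C)C)CCC[C@@H]1C[C@H](CC(=O)OC(C)(C)C)OC(C)(C)O1 | intermediate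
10 | 2-[(4R,6R)-6-[(4R)-4-[(tert-butyldimethylsilyl)oxy]-7-(trimethylsilyl)hept-6-yn-1-yl]-2,2-dimethyl-1,3-dioxan-4-yl]acetaldehyde | C[Si](C)(C)C#CC[C@H](O[Si](C)(C)C(C)(C)C)CCC[C@@H]1C[C@H](CC=O)OC(C)(C)O1 | intermediate
11 | methyltriphenylphosphonium bromide | [Br-].C[P+](c1ccccc1)(c1ccccc1)c1ccccc1 | starting material
12 | (4S,6R)-4-allyl-6-[(4R)-4-[(tert-butyldimethylsilyl)oxy]-7-(trimethylsilyl)hept-6-yn-1-yl]-2,2-dimethyl-1,3-dioxane (fragment W, C4–C16) | C[Si](C)(C)C#CC[C@H](O[Si](C)(C)C(C)(C)C)CCC[C@@H]1C[C@H](CC=C)OC(C)(C)O1 | intermediate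
13 | but-2-ynoic acid | CC#CC(=O)O | starting material
14 | (Z)-3-iodobut-2-enoic acid | OC(=O)/C=C(C)\I | intermediate
15 | rac-2-(but-3-en-1-yl)oxirane | C=CCCC1CO1 | starting material
16 | (S)-2-(but-3-en-1-yl)oxirane | C=CCC[C@H]1CO1 | intermediate
17 | (3-bromopropoxy)(tert-butyl)dimethylsilane | CC(C)(C)[Si](C)(C)OCCCBr | starting material
18 | (R)-9-[(tert-butyldimethylsilyl)oxy]non-1-en-5-ol | C=CCC[C@H](O)CCCCO[Si](C)(C)C(C)(C)C | intermediate
19 | (R)-5,9-bis[(tert-butyldimethylsilyl)oxy]non-1-ene | C=CCC[C@H](O[Si](C)(C)C(C)(C)C)CCCCO[Si](C)(C)C(C)(C)C | intermediate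
20 | B-alkyl-9-BBN adduct of 19 (boron on C25) | B1(CCCC[C@H](O[Si](C)(C)C(C)(C)C)CCCCO[Si](C)(C)C(C)(C)C)C2CCCC1CCC2 | intermediate (not isolated)
21 | (S)-5,9-bis[(tert-butyldimethylsilyl)oxy]nonan-1-ol | OCCCC[C@H](O[Si](C)(C)C(C)(C)C)CCCCO[Si](C)(C)C(C)(C)C | intermediate
22 | (R)-5,9-bis[(tert-butyldimethylsilyl)oxy]nonanal | O=CCCC[C@H](O[Si](C)(C)C(C)(C)C)CCCCO[Si](C)(C)C(C)(C)C | intermediate
23 | allylmagnesium bromide | C=CC[Mg]Br | starting material
24 | (4S,8R)-8,12-bis[(tert-butyldimethylsilyl)oxy]dodec-1-en-4-ol | C=CC[C@@H](O)CCC[C@H](O[Si](C)(C)C(C)(C)C)CCCCO[Si](C)(C)C(C)(C)C | intermediate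
25 | (4S,8R)-8,12-bis[(tert-butyldimethylsilyl)oxy]-4-[(4-methoxybenzyl)oxy]dodec-1-ene | C=CC[C@@H](OCc1ccc(OC)cc1)CCC[C@H](O[Si](C)(C)C(C)(C)C)CCCCO[Si](C)(C)C(C)(C)C | intermediate
26 | (4S,8R)-8,12-bis[(tert-butyldimethylsilyl)oxy]-4-[(4-methoxybenzyl)oxy]dodecan-2-one (C17–C28) | CC(=O)C[C@@H](OCc1ccc(OC)cc1)CCC[C@H](O[Si](C)(C)C(C)(C)C)CCCCO[Si](C)(C)C(C)(C)C | intermediate
27 | methyl 5,5-dimethoxypentanoate | COC(=O)CCCC(OC)OC | starting material
28 | 5,5-dimethoxypentanal | O=CCCCC(OC)OC | intermediate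
29 | (R)-8,8-dimethoxyoct-1-en-4-ol | C=CC[C@H](O)CCCC(OC)OC | intermediate
30 | (R)-tert-butyl[(8,8-dimethoxyoct-1-en-4-yl)oxy]dimethylsilane | C=CC[C@H](O[Si](C)(C)C(C)(C)C)CCCC(OC)OC | intermediate
31 | 1,2,4-trioxolane (ozonide) of 30, mixture at the ozonide carbon | C1OC(OO1)C[C@H](O[Si](C)(C)C(C)(C)C)CCCC(OC)OC | intermediate (not isolated)
32 | (R)-3-[(tert-butyldimethylsilyl)oxy]-7,7-dimethoxyheptanal | O=CC[C@H](O[Si](C)(C)C(C)(C)C)CCCC(OC)OC | intermediate
33 | (E)-but-2-ene | C/C=C/C | starting material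
34 | (3S,4R,6R)-6-[(tert-butyldimethylsilyl)oxy]-10,10-dimethoxy-3-methyldec-1-en-4-ol | C=C[C@H](C)[C@H](O)C[C@H](O[Si](C)(C)C(C)(C)C)CCCC(OC)OC | intermediate
35 | (Z)-hex-3-ene | CC/C=C\CC | starting material
36 | (5S,6R,8R)-8-[(tert-butyldimethylsilyl)oxy]-12,12-dimethoxy-5-methyldodec-3-en-6-ol (E/Z mixture) | CCC=C[C@H](C)[C@H](O)C[C@H](O[Si](C)(C)C(C)(C)C)CCCC(OC)OC | intermediate
37 | (5R,7R,8S)-5-[(tert-butyldimethylsilyl)oxy]-1,1-dimethoxy-8-methyldodecan-7-ol | CCCC[C@H](C)[C@H](O)C[C@H](O[Si](C)(C)C(C)(C)C)CCCC(OC)OC | intermediate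
38 | (5R,7R,8S)-5-[(tert-butyldimethylsilyl)oxy]-1,1-dimethoxy-8-methyldodecan-7-yl (Z)-3-iodobut-2-enoate | CCCC[C@H](C)[C@H](OC(=O)/C=C(C)\I)C[C@H](O[Si](C)(C)C(C)(C)C)CCCC(OC)OC | intermediate
39 | (5R,7R,8S)-5-[(tert-butyldimethylsilyl)oxy]-8-methyl-1-oxododecan-7-yl (Z)-3-iodobut-2-enoate (C29–C40 aldehyde with C1–C3) | CCCC[C@H](C)[C@H](OC(=O)/C=C(C)\I)C[C@H](O[Si](C)(C)C(C)(C)C)CCCC=O | intermediate
40 | dicyclohexylboron enolate of 26 (C27=C28) | C=C(OB(C1CCCCC1)C1CCCCC1)C[C@@H](OCc1ccc(OC)cc1)CCC[C@H](O[Si](C)(C)C(C)(C)C)CCCCO[Si](C)(C)C(C)(C)C | intermediate (not isolated)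
41 | aldol adduct: C29 hydroxyl, C27 ketone, C25 PMB ether, iodoenoate on O–C35 | CCCC[C@H](C)[C@H](OC(=O)/C=C(C)\I)C[C@H](O[Si](C)(C)C(C)(C)C)CCC[C@H](O)CC(=O)C[C@@H](OCc1ccc(OC)cc1)CCC[C@H](O[Si](C)(C)C(C)(C)C)CCCCO[Si](C)(C)C(C)(C)C | intermediate
42 | C27,C29-anti diol | CCCC[C@H](C)[C@H](OC(=O)/C=C(C)\I)C[C@H](O[Si](C)(C)C(C)(C)C)CCC[C@H](O)C[C@@H](O)C[C@@H](OCc1ccc(OC)cc1)CCC[C@H](O[Si](C)(C)C(C)(C)C)CCCCO[Si](C)(C)C(C)(C)C | intermediate
43 | C25/C27 p-methoxybenzylidene acetal (all-cis 1,3-dioxane) with free C29 hydroxyl | CCCC[C@H](C)[C@H](OC(=O)/C=C(C)\I)C[C@H](O[Si](C)(C)C(C)(C)C)CCC[C@H](O)C[C@@H]1C[C@@H](O[C@H](c2ccc(OC)cc2)O1)CCC[C@H](O[Si](C)(C)C(C)(C)C)CCCCO[Si](C)(C)C(C)(C)C | intermediate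
44 | fragment E (C1–C3 iodoenoate on O–C35; TBS at C17, C21, C29, C33; C25/C27 acetal) | CCCC[C@H](C)[C@H](OC(=O)/C=C(C)\I)C[C@H](O[Si](C)(C)C(C)(C)C)CCC[C@H](O[Si](C)(C)C(C)(C)C)C[C@@H]1C[C@@H](O[C@H](c2ccc(OC)cc2)O1)CCC[C@H](O[Si](C)(C)C(C)(C)C)CCCCO[Si](C)(C)C(C)(C)C | intermediate
45 | B-alkyl-9-BBN adduct of 12 (boron on C4) | C[Si](C)(C)C#CC[C@H](O[Si](C)(C)C(C)(C)C)CCC[C@@H]1C[C@H](CCCB2C3CCCC2CCC3)OC(C)(C)O1 | intermediate (not isolated)
46 | seco ester with C16 trimethylsilyl alkyne and C17 TBS ether | CCCC[C@H](C)[C@H](OC(=O)/C=C(C)\CCC[C@H]1C[C@@H](CCC[C@@H](O[Si](C)(C)C(C)(C)C)CC#C[Si](C)(C)C)OC(C)(C)O1)C[C@H](O[Si](C)(C)C(C)(C)C)CCC[C@H](O[Si](C)(C)C(C)(C)C)C[C@@H]1C[C@@H](O[C@H](c2ccc(OC)cc2)O1)CCC[C@H](O[Si](C)(C)C(C)(C)C)CCCCO[Si](C)(C)C(C)(C)C | intermediate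
47 | seco ester with C16 iodoalkyne and C17 TBS ether | CCCC[C@H](C)[C@H](OC(=O)/C=C(C)\CCC[C@H]1C[C@@H](CCC[C@@H](O[Si](C)(C)C(C)(C)C)CC#CI)OC(C)(C)O1)C[C@H](O[Si](C)(C)C(C)(C)C)CCC[C@H](O[Si](C)(C)C(C)(C)C)C[C@@H]1C[C@@H](O[C@H](c2ccc(OC)cc2)O1)CCC[C@H](O[Si](C)(C)C(C)(C)C)CCCCO[Si](C)(C)C(C)(C)C | intermediate
48 | seco ester with C16 iodoalkyne and C17 primary alcohol | CCCC[C@H](C)[C@H](OC(=O)/C=C(C)\CCC[C@H]1C[C@@H](CCC[C@@H](O[Si](C)(C)C(C)(C)C)CC#CI)OC(C)(C)O1)C[C@H](O[Si](C)(C)C(C)(C)C)CCC[C@H](O[Si](C)(C)C(C)(C)C)C[C@@H]1C[C@@H](O[C@H](c2ccc(OC)cc2)O1)CCC[C@H](O[Si](C)(C)C(C)(C)C)CCCCO | intermediate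
49 | seco ester with C16 iodoalkyne and C17 aldehyde | CCCC[C@H](C)[C@H](OC(=O)/C=C(C)\CCC[C@H]1C[C@@H](CCC[C@@H](O[Si](C)(C)C(C)(C)C)CC#CI)OC(C)(C)O1)C[C@H](O[Si](C)(C)C(C)(C)C)CCC[C@H](O[Si](C)(C)C(C)(C)C)C[C@@H]1C[C@@H](O[C@H](c2ccc(OC)cc2)O1)CCC[C@H](O[Si](C)(C)C(C)(C)C)CCCC=O | intermediate
50 | C16 alkynylchromium chloride carrying the deprotonated ligand L (trivalent chromium; configuration of L not encoded in the SMILES here or in the Remarks) | CCCC[C@H](C)[C@H](OC(=O)/C=C(C)\CCC[C@H]1C[C@@H](CCC[C@@H](O[Si](C)(C)C(C)(C)C)CC#C[Cr](Cl)N(S(C)(=O)=O)c2c(C)cccc2C2=NC(C(C)C)CO2)OC(C)(C)O1)C[C@H](O[Si](C)(C)C(C)(C)C)CCC[C@H](O[Si](C)(C)C(C)(C)C)C[C@@H]1C[C@@H](O[C@H](c2ccc(OC)cc2)O1)CCC[C@H](O[Si](C)(C)C(C)(C)C)CCCC=O | intermediate (not isolated)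
51 | 36-membered lactone with C15≡C16 alkyne and free C17 propargylic hydroxyl (target-sense C17), fully protected elsewhere | CCCC[C@H](C)[C@H]1C[C@H](O[Si](C)(C)C(C)(C)C)CCC[C@H](O[Si](C)(C)C(C)(C)C)C[C@@H]2C[C@@H](O[C@H](c3ccc(OC)cc3)O2)CCC[C@H](O[Si](C)(C)C(C)(C)C)CCC[C@H](O)C#CC[C@H](O[Si](C)(C)C(C)(C)C)CCC[C@@H]2C[C@@H](OC(C)(C)O2)CCC/C(C)=C\C(=O)O1 | intermediate
52 | protected saturated 36-membered lactone (free C17 hydroxyl) | CCCC[C@H](C)[C@H]1C[C@H](O[Si](C)(C)C(C)(C)C)CCC[C@H](O[Si](C)(C)C(C)(C)C)C[C@@H]2C[C@@H](O[C@H](c3ccc(OC)cc3)O2)CCC[C@H](O[Si](C)(C)C(C)(C)C)CCC[C@H](O)CCC[C@H](O[Si](C)(C)C(C)(C)C)CCC[C@@H]2C[C@@H](OC(C)(C)O2)CCC/C(C)=C\C(=O)O1 | intermediate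
53 | (3Z,8S,10R,14S,18R,22R,26S,28S,30S,34R,36R)-36-[(2S)-hexan-2-yl]-8,10,14,18,22,26,28,30,34-nonahydroxy-4-methyl-1-oxacyclohexatriacont-3-en-2-one | CCCC[C@H](C)[C@H]1C[C@H](O)CCC[C@H](O)C[C@@H](O)C[C@@H](O)CCC[C@H](O)CCC[C@H](O)CCC[C@H](O)CCC[C@@H](O)C[C@@H](O)CCC/C(C)=C\C(=O)O1 | target

## Step count and risks

Total step count: 37. Longest linear sequence: 20 steps (steps 18–26, then 27–37, from methyl 5,5-dimethoxypentanoate 27).

Steps most likely to fail:

1. Step 35 (proposed new method). Risk: insufficient facial discrimination at C17 by the ligand-bound chromium reagent, or oligomerisation competing with ring closure. Fallback (known chemistry): the fallback sets out from 49. Ligand-free Nozaki–Hiyama–Kishi macrocyclisation (CrCl2, THF, high dilution) would give the 36-membered propargylic alcohols as a C17 epimer mixture F1. Dess–Martin oxidation would give the macrocyclic ynone F2. Noyori transfer hydrogenation with RuCl[(S,S)-TsDPEN](p-cymene) in iPrOH would then set C17 by reduction of the ynone and return to the route at 51.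

2. Step 36. Risk: over-reduction of the C2=C3 enoate, or stalling at the alkene stage in the macrocycle. Fallback: from 51, semihydrogenation over Pd/CaCO3 poisoned with Pb(OAc)2 (quinoline, H2) to the (Z)-allylic alcohol F3, then diimide reduction (o-nitrobenzenesulfonylhydrazide, Et3N, CH2Cl2) of the disubstituted alkene; this returns to the route at 52.

3. Step 5. Risk: weak catalyst control at C13 on this substrate and competing allenyl transfer. Fallback: from 6, Corey–Chaykovsky epoxidation (Me3S+ I−, NaH, DMSO/THF) to the terminal epoxide as a C13 epimer mixture F4. Hydrolytic kinetic resolution with (R,R)-(salen)Co(OAc) would give the single epoxide F5. Opening with lithium (trimethylsilyl)acetylide and BF3·OEt2 (THF, −78 °C) returns to the route at 8, with C13 taken from the resolved epoxide and not from a catalytic addition.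

Further compounds
F1 | step 35 | 36-membered propargylic alcohol, mixture of C17 epimers | CCCC[C@H](C)[C@H]1C[C@H](O[Si](C)(C)C(C)(C)C)CCC[C@H](O[Si](C)(C)C(C)(C)C)C[C@@H]2C[C@@H](O[C@H](c3ccc(OC)cc3)O2)CCC[C@H](O[Si](C)(C)C(C)(C)C)CCCC(O)C#CC[C@H](O[Si](C)(C)C(C)(C)C)CCC[C@@H]2C[C@@H](OC(C)(C)O2)CCC/C(C)=C\C(=O)O1
F2 | step 35 | 36-membered C17 ynone | CCCC[C@H](C)[C@H]1C[C@H](O[Si](C)(C)C(C)(C)C)CCC[C@H](O[Si](C)(C)C(C)(C)C)C[C@@H]2C[C@@H](O[C@H](c3ccc(OC)cc3)O2)CCC[C@H](O[Si](C)(C)C(C)(C)C)CCCC(=O)C#CC[C@H](O[Si](C)(C)C(C)(C)C)CCC[C@@H]2C[C@@H](OC(C)(C)O2)CCC/C(C)=C\C(=O)O1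
F3 | step 36 | 36-membered (15Z)-allylic alcohol | CCCC[C@H](C)[C@H]1C[C@H](O[Si](C)(C)C(C)(C)C)CCC[C@H](O[Si](C)(C)C(C)(C)C)C[C@@H]2C[C@@H](O[C@H](c3ccc(OC)cc3)O2)CCC[C@H](O[Si](C)(C)C(C)(C)C)CCC[C@H](O)/C=C\C[C@H](O[Si](C)(C)C(C)(C)C)CCC[C@@H]2C[C@@H](OC(C)(C)O2)CCC/C(C)=C\C(=O)O1
F4 | step 5 | tert-butyl 2-[(4R,6R)-2,2-dimethyl-6-[3-(oxiran-2-yl)propyl]-1,3-dioxan-4-yl]acetate, mixture of C13 epimers | C1OC1CCC[C@@H]1C[C@H](CC(=O)OC(C)(C)C)OC(C)(C)O1
F5 | step 5 | tert-butyl 2-[(4R,6R)-2,2-dimethyl-6-[3-[(2R)-oxiran-2-yl]propyl]-1,3-dioxan-4-yl]acetate | C1[C@H](O1)CCC[C@@H]2C[C@H](CC(=O)OC(C)(C)C)OC(C)(C)O2
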